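**Plan**
1. Retrosynthesis: the pyran ring of the 2H-chromene is cut first, at C4–C4a and at O1–C2, giving triphenol 13 and prenal 14. Next the ArCH2–CH2Ar bond of the bibenzyl is cut, then the aryl–prenyl bond, leading back to methyl orsellinate 1.
2. Forward: ring A is bought as 1. Its C4 hydroxyl is masked, the prenyl group is put on C3 by phenoxide ortho C-alkylation, the C2 hydroxyl is masked, the ring B arm is joined at the lithiated C6 methyl, the three acetals are removed, and the pyran ring (ring C) is closed last.
3. Enabling feature (benzoate numbering of ring A in 13): C5 is the only ring A carbon that still carries hydrogen. It is ortho to the free C4 hydroxyl and para to the C2 hydroxyl, so it is an enol-like nucleophile. Once an enal has condensed there, the neighbouring C4 oxygen can close the 1-oxatriene O=C4–C5=CH–CH=CMe2. C3, the carbon that would otherwise react, is blocked by the prenyl group.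
4. Stereochemistry: the target has no stereocentre. The ring alkene is cis by ring size and both side-chain alkenes end in two identical methyl groups.

Key step: step 8

Assumption: because the target is achiral, no stereocontrol is planned.

**Route**

Step 1
Reactants: 1 methyl 2,4-dihydroxy-6-methylbenzoate (methyl orsellinate)
Product: 2 methyl 2-hydroxy-4-(methoxymethoxy)-6-methylbenzoate
Conditions: MOMCl (1.1 equiv), i-Pr2NEt, CH2Cl2, 0 °C to rt
Reagents that add atoms: chloromethyl methyl ether (MOMCl), COCCl
Why: Williamson-type O-alkylation should take place only at the free, more acidic C4 hydroxyl (para to the ester), because the C2 hydroxyl is held in a hydrogen bond to the ester carbonyl.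

Step 2
Reactants: 2 methyl 2-hydroxy-4-(methoxymethoxy)-6-methylbenzoate; 3 1-bromo-3-methylbut-2-ene (prenyl bromide)
Product: 5 methyl 2-hydroxy-4-(methoxymethoxy)-6-methyl-3-(3-methylbut-2-enyl)benzoate, via sodium phenoxide 4 (not isolated)
Conditions: NaH (1.1 equiv), toluene, rt; then 3 (1.2 equiv), 60 °C
Reagents that add atoms: none
Why: Ortho C-alkylation of a phenoxide contact ion pair in a non-polar solvent, a reaction type with close precedent on 2-hydroxy-4-alkoxy-6-substituted benzoates; C3 is the only unsubstituted carbon ortho to the phenoxide oxygen, the C4 oxygen is blocked, and SN2 attack at the CH2 of 3 followed by re-aromatisation gives the linear prenyl group.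

Step 3
Reactants: 5 methyl 2-hydroxy-4-(methoxymethoxy)-6-methyl-3-(3-methylbut-2-enyl)benzoate
Product: 7 methyl 2,4-bis(methoxymethoxy)-6-methyl-3-(3-methylbut-2-enyl)benzoate, via sodium phenoxide 6 (not isolated)
Conditions: NaH, DMF, 0 °C; then MOMCl, 0 °C to rt
Reagents that add atoms: chloromethyl methyl ether (MOMCl), COCCl
Why: In a dipolar aprotic solvent the free phenoxide should react at oxygen (Williamson etherification), which removes the acidic proton before the benzylic deprotonation of step 6.

Step 4
Reactants: 8 4-(methoxymethoxy)benzaldehyde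
Product: 9 [4-(methoxymethoxy)phenyl]methanol
Conditions: NaBH4, MeOH, 0 °C
Reagents that add atoms: none
Why: Standard hydride reduction of an aromatic aldehyde; the acetal is inert to it.

Step 5
Reactants: 9 [4-(methoxymethoxy)phenyl]methanol
Product: 10 1-(bromomethyl)-4-(methoxymethoxy)benzene
Conditions: CBr4, PPh3, CH2Cl2, 0 °C; product used at once
Reagents that add atoms: tetrabromomethane, BrC(Br)(Br)Br
Why: Appel bromination runs under neutral conditions, so the acid-labile acetal and the reactive 4-alkoxybenzyl bromide should survive.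

Step 6
Reactants: 7 methyl 2,4-bis(methoxymethoxy)-6-methyl-3-(3-methylbut-2-enyl)benzoate; 10 1-(bromomethyl)-4-(methoxymethoxy)benzene
Product: 12 methyl 2,4-bis(methoxymethoxy)-6-{2-[4-(methoxymethoxy)phenyl]ethyl}-3-(3-methylbut-2-enyl)benzoate, via benzylic lithium species 11 (not isolated)
Conditions: LiN(i-Pr)2 (1.2 equiv), THF, −78 °C; then 10 (1.2 equiv), −78 to −40 °C
Reagents that add atoms: none
Why: Lateral lithiation of an ortho-toluate (the C6 methyl is conjugated with the ester and is the most acidic C–H) followed by SN2 alkylation with a benzylic bromide should form the bibenzyl CH2–CH2 bond without any reduction step that would endanger the prenyl alkene.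

Step 7
Reactants: 12 methyl 2,4-bis(methoxymethoxy)-6-{2-[4-(methoxymethoxy)phenyl]ethyl}-3-(3-methylbut-2-enyl)benzoate
Product: 13 methyl 2,4-dihydroxy-6-[2-(4-hydroxyphenyl)ethyl]-3-(3-methylbut-2-enyl)benzoate
Conditions: 3 M aq. HCl, MeOH, 40 °C
Reagents that add atoms: none
Why: Acid-catalysed acetal exchange with methanol should remove all three methoxymethyl groups; dilute acid at moderate temperature is chosen to avoid cyclisation of the prenyl group onto a neighbouring phenol.

Step 8
Reactants: 13 methyl 2,4-dihydroxy-6-[2-(4-hydroxyphenyl)ethyl]-3-(3-methylbut-2-enyl)benzoate; 14 3-methylbut-2-enal (prenal)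
Product: 16 methyl 7-hydroxy-5-[2-(4-hydroxyphenyl)ethyl]-2,2-dimethyl-8-(3-methylbut-2-enyl)-2H-chromene-6-carboxylate (target), via ortho-quinone methide 15 (not isolated)
Conditions: 14 (3 equiv), ethylenediammonium diacetate (20 mol %), toluene, 110 °C
Reagents that add atoms: none
Why: The diammonium salt activates the aldehyde of 14 by iminium catalysis, C5 of ring A of 13 attacks it in a Knoevenagel/aldol-type C–C bond formation, and loss of the amine gives ortho-quinone methide 15, whose 1-oxatriene unit O=C4–C5=CH–CH=CMe2 then closes thermally. The closest known reaction type is the amine-salt-catalysed formal [3+3] chromene annulation of resorcinols and 2,4-dihydroxyaryl carbonyl compounds with enals (tandem Knoevenagel condensation and oxa-6π electrocyclisation). Ring C is closed by a disrotatory oxa-6π electrocyclisation that forms the O–CMe2 bond and restores the aromaticity of ring A. No stereocentre is formed, because the new sp3 carbon carries two methyl groups and the ring alkene can only be cis. The step needs site selectivity on ring A, the right choice of ring A oxygen, and chemoselectivity against ring B: C5 is the only unsubstituted carbon of ring A because C3 carries the prenyl group, only the C4 oxygen is ortho to C5 while the C2 hydroxyl is para to it and hydrogen-bonded to the ester, and the monohydric ring B lacks the second donor that makes a phenol carbon nucleophilic enough under these conditions.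

**Compound list**
1 | methyl 2,4-dihydroxy-6-methylbenzoate (methyl orsellinate) | COC(=O)c1c(C)cc(O)cc1O | starting material
2 | methyl 2-hydroxy-4-(methoxymethoxy)-6-methylbenzoate | COCOc1cc(C)c(C(=O)OC)c(O)c1 | intermediate
3 | 1-bromo-3-methylbut-2-ene (prenyl bromide) | CC(C)=CCBr | starting material
4 | sodium phenoxide of 2 (not isolated) | COCOc1cc(C)c(C(=O)OC)c([O-])c1.[Na+] | intermediate
5 | methyl 2-hydroxy-4-(methoxymethoxy)-6-methyl-3-(3-methylbut-2-enyl)benzoate | COCOc1cc(C)c(C(=O)OC)c(O)c1CC=C(C)C | intermediate
6 | sodium phenoxide of 5 (not isolated) | COCOc1cc(C)c(C(=O)OC)c([O-])c1CC=C(C)C.[Na+] | intermediate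
7 | methyl 2,4-bis(methoxymethoxy)-6-methyl-3-(3-methylbut-2-enyl)benzoate | COCOc1cc(C)c(C(=O)OC)c(OCOC)c1CC=C(C)C | intermediate
8 | 4-(methoxymethoxy)benzaldehyde | COCOc1ccc(C=O)cc1 | starting material
9 | [4-(methoxymethoxy)phenyl]methanol | COCOc1ccc(CO)cc1 | intermediate
10 | 1-(bromomethyl)-4-(methoxymethoxy)benzene | COCOc1ccc(CBr)cc1 | intermediate
11 | benzylic lithium species from 7, lithiated at the C6 methyl (not isolated) | COCOc1cc(C[Li])c(C(=O)OC)c(OCOC)c1CC=C(C)C | intermediate
12 | methyl 2,4-bis(methoxymethoxy)-6-{2-[4-(methoxymethoxy)phenyl]ethyl}-3-(3-methylbut-2-enyl)benzoate | COCOc1ccc(CCc2cc(OCOC)c(CC=C(C)C)c(OCOC)c2C(=O)OC)cc1 | intermediate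
13 | methyl 2,4-dihydroxy-6-[2-(4-hydroxyphenyl)ethyl]-3-(3-methylbut-2-enyl)benzoate | COC(=O)c1c(O)c(CC=C(C)C)c(O)cc1CCc1ccc(O)cc1 | intermediate
14 | 3-methylbut-2-enal (prenal) | CC(C)=CC=O | starting material
15 | ortho-quinone methide: methyl 2-hydroxy-6-[2-(4-hydroxyphenyl)ethyl]-3-(3-methylbut-2-enyl)-5-(3-methylbut-2-enylidene)-4-oxocyclohexa-1,6-diene-1-carboxylate, side chain cis to the C4 carbonyl (not isolated) | COC(=O)C1=C(CCc2ccc(O)cc2)/C(=C/C=C(C)C)C(=O)C(CC=C(C)C)=C1O | intermediate
16 | methyl 7-hydroxy-5-[2-(4-hydroxyphenyl)ethyl]-2,2-dimethyl-8-(3-methylbut-2-enyl)-2H-chromene-6-carboxylate | COC(=O)c1c(O)c(CC=C(C)C)c2c(c1CCc1ccc(O)cc1)C=CC(C)(C)O2 | target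

**Count**
Total steps: 8. Longest linear sequence: 6 (steps 1, 2, 3, 6, 7, 8); steps 4 and 5 form the side branch.

**Steps most likely to fail**

Step 8. The C–C bond formation at C5 may be too slow, because this carbon is flanked by the C6 side chain and ring A is deactivated by the ester; prenal may then be lost to self-condensation, or ring B may begin to react. Fallback, from 13: the most acidic hydroxyl (C4–OH, para to the ester) should be O-alkylated selectively with 3-chloro-3-methylbut-1-yne (1 equiv DBU, catalytic CuCl2, MeCN, 0 °C). This should give methyl 2-hydroxy-6-[2-(4-hydroxyphenyl)ethyl]-3-(3-methylbut-2-enyl)-4-[(2-methylbut-3-yn-2-yl)oxy]benzoate F1. Heating F1 in xylene at 140 °C should trigger a propargyl Claisen rearrangement to C5 (the only free ortho carbon), a 1,5-hydrogen shift to 15 and the same oxa-6π closure, which returns to the route at 16.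

Step 2. Alkylation may go to oxygen instead of carbon, may occur at the tertiary end of the allyl unit, or may take place twice. Fallback, from 2: the C2 hydroxyl should be etherified with 3-chloro-3-methylbut-1-yne (DBU, catalytic CuCl2, MeCN) to give methyl 4-(methoxymethoxy)-6-methyl-2-[(2-methylbut-3-yn-2-yl)oxy]benzoate F2. Semi-hydrogenation (H2, Pd/CaCO3 poisoned with Pb(OAc)2, quinoline, EtOAc) should give methyl 4-(methoxymethoxy)-6-methyl-2-[(2-methylbut-3-en-2-yl)oxy]benzoate F3. An aromatic Claisen rearrangement of F3 (N,N-diethylaniline, 120 °C) should deliver the allyl unit with inversion, as a linear prenyl group, to C3, the only free ortho carbon, which returns to the route at 5.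

Step 6. The benzylic anion may condense with the methyl ester of a second molecule, may be quenched by proton transfer from the benzylic-allylic CH2 of the prenyl group, or the product may be alkylated a second time. Fallback, from 2, reversing the order of the two C–C bond formations: treatment with LiN(i-Pr)2 (2.2 equiv, THF, −78 °C) should give the phenoxide/benzylic dilithium dianion of 2 F4. Alkylation of F4 with 10 should give methyl 2-hydroxy-4-(methoxymethoxy)-6-{2-[4-(methoxymethoxy)phenyl]ethyl}benzoate F5. Ortho C-prenylation of F5 (NaH, toluene, then 3, 60 °C), on the substrate class with the closest precedent, should give methyl 2-hydroxy-4-(methoxymethoxy)-6-{2-[4-(methoxymethoxy)phenyl]ethyl}-3-(3-methylbut-2-enyl)benzoate F6. Acetal cleavage of F6 under the conditions of step 7 returns to the route at 13.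

**Further compounds**
F1 | step 8 | methyl 2-hydroxy-6-[2-(4-hydroxyphenyl)ethyl]-3-(3-methylbut-2-enyl)-4-[(2-methylbut-3-yn-2-yl)oxy]benzoate | COC(=O)c1c(O)c(CC=C(C)C)c(OC(C)(C)C#C)cc1CCc1ccc(O)cc1
F2 | step 2 | methyl 4-(methoxymethoxy)-6-methyl-2-[(2-methylbut-3-yn-2-yl)oxy]benzoate | COCOc1cc(C)c(C(=O)OC)c(OC(C)(C)C#C)c1
F3 | step 2 | methyl 4-(methoxymethoxy)-6-methyl-2-[(2-methylbut-3-en-2-yl)oxy]benzoate | COCOc1cc(C)c(C(=O)OC)c(OC(C)(C)C=C)c1
F4 | step 6 | dilithium phenoxide/benzylic dianion of 2 (not isolated) | COCOc1cc(C[Li])c(C(=O)OC)c(O[Li])c1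
F5 | step 6 | methyl 2-hydroxy-4-(methoxymethoxy)-6-{2-[4-(methoxymethoxy)phenyl]ethyl}benzoate | COCOc1ccc(CCc2cc(OCOC)cc(O)c2C(=O)OC)cc1
F6 | step 6 | methyl 2-hydroxy-4-(methoxymethoxy)-6-{2-[4-(methoxymethoxy)phenyl]ethyl}-3-(3-methylbut-2-enyl)benzoate | COCOc1ccc(CCc2cc(OCOC)c(CC=C(C)C)c(O)c2C(=O)OC)cc1
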